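The dihydrofuran ring is closed last at its aryl ether bond, O1–C7a, by an intramolecular SNAr reaction. The disconnection exploits the para relationship on ring A between C7a and C5, the carbon that carries the stilbene olefin: at the aldehyde oxidation level this carbon activates a C7a–F bond for attack by the C2 alkoxide and is then converted into the E-olefin by a Horner–Wadsworth–Emmons reaction in the same flask. The precursor is an open-chain (1S,2S)-1,2,2-triarylethanol whose two stereocenters come from one asymmetric transfer hydrogenation with dynamic kinetic resolution of a 1,2,2-triarylethanone, itself made by two palladium-catalysed ketone α-arylations.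

Key step: step 5

Remark: benzofuran numbering is used for the target (O1, C2, C3, C3a, C4 to C7, C7a; ring A is the benzo ring). The target SMILES is the trans-(2S,3S) isomer. All six phenols are carried as methyl ethers, and 1, 2, 4 and 8 are taken as commercial.

Step 1
Reactants: 1 1-(3,4-dimethoxyphenyl)ethan-1-one; 2 1-bromo-3,5-dimethoxybenzene
Product: 3 1-(3,4-dimethoxyphenyl)-2-(3,5-dimethoxyphenyl)ethan-1-one
Conditions: Pd2(dba)3 (1 mol %), Xantphos (2.2 mol %), NaOtBu (2.2 equiv), 1 (1.2 equiv), toluene, 80 °C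
Reagents that add atoms: none
Why: Palladium-catalysed α-arylation of a methyl ketone enolate (Buchwald–Hartwig type), in which the wide-bite-angle ligand and the lower reactivity of the more stabilised product enolate should stop the reaction at monoarylation.

Step 2
Reactants: 3 1-(3,4-dimethoxyphenyl)-2-(3,5-dimethoxyphenyl)ethan-1-one; 4 2-(3-bromo-4-fluorophenyl)-1,3-dioxolane
Product: 5 rac-1-(3,4-dimethoxyphenyl)-2-(3,5-dimethoxyphenyl)-2-[5-(1,3-dioxolan-2-yl)-2-fluorophenyl]ethan-1-one
Conditions: Pd(OAc)2 (2 mol %), P(tBu)3·HBF4 (4 mol %), NaOtBu (2.2 equiv), toluene, 90 °C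
Reagents that add atoms: none
Why: Second palladium-catalysed ketone α-arylation, in which only the C–Br bond of 4 should react while the unactivated C–F bond and the acetal are inert, and which gives the doubly benzylic α-stereocenter as a racemate that stays configurationally labile, as step 3 requires.

Step 3
Reactants: 5 rac-1-(3,4-dimethoxyphenyl)-2-(3,5-dimethoxyphenyl)-2-[5-(1,3-dioxolan-2-yl)-2-fluorophenyl]ethan-1-one
Product: 6 (1S,2S)-1-(3,4-dimethoxyphenyl)-2-(3,5-dimethoxyphenyl)-2-[5-(1,3-dioxolan-2-yl)-2-fluorophenyl]ethan-1-ol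
Conditions: RuCl[(S,S)-TsDPEN](p-cymene) (2 mol %), HCO2H/Et3N (1:1), DMF, 40 °C
Reagents that add atoms: none
Why: Noyori–Ikariya asymmetric transfer hydrogenation with dynamic kinetic resolution, in which the (S,S)-catalyst should set C1 as (S) as it does for deoxybenzoins, the α-centre racemises by amine-mediated enolisation, and the ketone enantiomer that can place the bulkier, electron-poorer 2-fluoroaryl group anti to the incoming hydride (Felkin–Anh) should be reduced faster, which sets C2 as (S).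

Step 4
Reactants: 6 (1S,2S)-1-(3,4-dimethoxyphenyl)-2-(3,5-dimethoxyphenyl)-2-[5-(1,3-dioxolan-2-yl)-2-fluorophenyl]ethan-1-ol
Product: 7 3-[(1S,2S)-2-(3,4-dimethoxyphenyl)-1-(3,5-dimethoxyphenyl)-2-hydroxyethyl]-4-fluorobenzaldehyde
Conditions: 1 M aq. HCl, THF (1:4), 0 °C → rt
Reagents that add atoms: water, O
Why: Acid-catalysed hydrolysis of an aryl dioxolane, which in dilute acid at or below room temperature should free the aldehyde without ionising the benzylic alcohol or touching either stereocenter.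

Step 5
Reactants: 7 3-[(1S,2S)-2-(3,4-dimethoxyphenyl)-1-(3,5-dimethoxyphenyl)-2-hydroxyethyl]-4-fluorobenzaldehyde; 8 diethyl [(3,5-dimethoxyphenyl)methyl]phosphonate
Product: 10 (2S,3S)-2-(3,4-dimethoxyphenyl)-3-(3,5-dimethoxyphenyl)-5-[(E)-2-(3,5-dimethoxyphenyl)ethenyl]-2,3-dihydro-1-benzofuran, via dihydrobenzofuran-5-carbaldehyde 9 (not isolated)
Conditions: KN(SiMe3)2 (1.05 equiv), THF, −20 → 0 °C; then potassium salt of 8 (from 8, 1.3 equiv, and KN(SiMe3)2, 1.3 equiv, THF, 0 °C), 0 °C → rt
Reagents that add atoms: none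
Why: The potassium alkoxide of 7 adds to C7a of ring A, whose C–F bond is activated by the para formyl group at C5, to give a Meisenheimer complex that expels fluoride (addition–elimination SNAr); the closest known reaction type is the intramolecular O-arylation of alkoxides with 4-fluorobenzaldehydes and other para-acceptor aryl fluorides. The five-membered ring closes in a 5-exo-trig mode. No stereocenter is formed: C2 and C3 are carried over from 7 without any bond to them being broken, so the (1S,2S)-alcohol can give only the trans-(2S,3S) ring. The step needs O-attack at C7a to win over reversible addition of the alkoxide to the aldehyde, hydride transfer to it and deprotonation at C3; the non-nucleophilic base, the low temperature and the high effective molarity of a five-ring closure onto an activated fluoride should secure this. The formyl group that served as activator is then used up in the same flask by the Horner–Wadsworth–Emmons reaction with the anion of 8, which should give the E-olefin through the usual preference of semi-stabilised benzylphosphonates with aryl aldehydes.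

Step 6
Reactants: 10 (2S,3S)-2-(3,4-dimethoxyphenyl)-3-(3,5-dimethoxyphenyl)-5-[(E)-2-(3,5-dimethoxyphenyl)ethenyl]-2,3-dihydro-1-benzofuran
Product: 11 4-[(2S,3S)-3-(3,5-dihydroxyphenyl)-5-[(E)-2-(3,5-dihydroxyphenyl)ethenyl]-2,3-dihydro-1-benzofuran-2-yl]benzene-1,2-diol (CNP0207985.1)
Conditions: BBr3 (12 equiv), CH2Cl2, −78 → 0 °C; then ice-water
Reagents that add atoms: none
Why: Lewis-acid cleavage of aryl methyl ethers (boron coordination, then bromide attack at methyl), during which a reversible ionisation of the benzylic C2–O1 bond can only re-close to the thermodynamically preferred trans ring, while C3, which fixes the absolute configuration, has no pathway for epimerisation.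

Compound list
1 | 1-(3,4-dimethoxyphenyl)ethan-1-one (3',4'-dimethoxyacetophenone) | CC(=O)c1ccc(OC)c(OC)c1 | starting material
2 | 1-bromo-3,5-dimethoxybenzene | COc1cc(Br)cc(OC)c1 | starting material
3 | 1-(3,4-dimethoxyphenyl)-2-(3,5-dimethoxyphenyl)ethan-1-one | COc1cc(CC(=O)c2ccc(OC)c(OC)c2)cc(OC)c1 | intermediate
4 | 2-(3-bromo-4-fluorophenyl)-1,3-dioxolane | Fc1ccc(cc1Br)C1OCCO1 | starting material
5 | rac-1-(3,4-dimethoxyphenyl)-2-(3,5-dimethoxyphenyl)-2-[5-(1,3-dioxolan-2-yl)-2-fluorophenyl]ethan-1-one | O=C(c1ccc(OC)c(OC)c1)C(c1cc(OC)cc(OC)c1)c1cc(C2OCCO2)ccc1F | intermediate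
6 | (1S,2S)-1-(3,4-dimethoxyphenyl)-2-(3,5-dimethoxyphenyl)-2-[5-(1,3-dioxolan-2-yl)-2-fluorophenyl]ethan-1-ol | O[C@H](c1ccc(OC)c(OC)c1)[C@@H](c1cc(OC)cc(OC)c1)c1cc(C2OCCO2)ccc1F | intermediate
7 | 3-[(1S,2S)-2-(3,4-dimethoxyphenyl)-1-(3,5-dimethoxyphenyl)-2-hydroxyethyl]-4-fluorobenzaldehyde | O[C@H](c1ccc(OC)c(OC)c1)[C@@H](c1cc(OC)cc(OC)c1)c1cc(C=O)ccc1F | intermediate
8 | diethyl [(3,5-dimethoxyphenyl)methyl]phosphonate | CCOP(=O)(Cc1cc(OC)cc(OC)c1)OCC | starting material
9 | (2S,3S)-2-(3,4-dimethoxyphenyl)-3-(3,5-dimethoxyphenyl)-2,3-dihydro-1-benzofuran-5-carbaldehyde (not isolated) | O=Cc1ccc2c(c1)[C@H](c1cc(OC)cc(OC)c1)[C@@H](c1ccc(OC)c(OC)c1)O2 | intermediate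
10 | (2S,3S)-2-(3,4-dimethoxyphenyl)-3-(3,5-dimethoxyphenyl)-5-[(E)-2-(3,5-dimethoxyphenyl)ethenyl]-2,3-dihydro-1-benzofuran | COc1cc(OC)cc(/C=C/c2ccc3c(c2)[C@H](c2cc(OC)cc(OC)c2)[C@@H](c2ccc(OC)c(OC)c2)O3)c1 | intermediate
11 | 4-[(2S,3S)-3-(3,5-dihydroxyphenyl)-5-[(E)-2-(3,5-dihydroxyphenyl)ethenyl]-2,3-dihydro-1-benzofuran-2-yl]benzene-1,2-diol | Oc1cc(O)cc(/C=C/c2ccc3c(c2)[C@H](c2cc(O)cc(O)c2)[C@@H](c2ccc(O)c(O)c2)O3)c1 | target

Total step count: 6. Longest linear sequence: 6 steps (1 → 3 → 5 → 6 → 7 → 10 → 11).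

Steps most likely to fail

Step 3 (transfer hydrogenation with dynamic kinetic resolution). What may go wrong: poor discrimination between the two α-aryl groups, or enolisation that is slow relative to reduction, so that the configuration at C2 of the alcohol is not controlled although C1 is. Fallback, from 5 back to 6: the dynamic resolution is given up and the reduction is used only for the catalyst-controlled setting of C1 as (S). Both products are then single enantiomers. Alcohol 6 is separated by chromatography or crystallisation from its diastereomer (1S,2R)-1-(3,4-dimethoxyphenyl)-2-(3,5-dimethoxyphenyl)-2-[5-(1,3-dioxolan-2-yl)-2-fluorophenyl]ethan-1-ol F1. F1 is oxidised with Dess–Martin periodinane (NaHCO3, CH2Cl2, 0 °C) back to ketone 5, whose α-centre racemises again, and is resubmitted to the reduction.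

Step 6 (global demethylation). What may go wrong: acid-induced ionisation of the C2–O1 bond and protonation of the electron-rich stilbene, leading to cationic side reactions, together with incomplete cleavage of six ethers. Fallback, from 9 back to 11: step 5 is stopped after the ring closure (NH4Cl quench before the phosphonate is added) and 9 is isolated. Its four methyl ethers are cleaved with BBr3 (CH2Cl2, −78 → 0 °C) while no olefin is present, to give (2S,3S)-2-(3,4-dihydroxyphenyl)-3-(3,5-dihydroxyphenyl)-2,3-dihydro-1-benzofuran-5-carbaldehyde F2. Silylation (TBSCl, imidazole, DMF) gives (2S,3S)-2-[3,4-bis(tert-butyldimethylsilyloxy)phenyl]-3-[3,5-bis(tert-butyldimethylsilyloxy)phenyl]-2,3-dihydro-1-benzofuran-5-carbaldehyde F3. Wittig methylenation (Ph3PCH3Br, KN(SiMe3)2, THF, −78 → 0 °C) gives (2S,3S)-2-[3,4-bis(tert-butyldimethylsilyloxy)phenyl]-3-[3,5-bis(tert-butyldimethylsilyloxy)phenyl]-5-ethenyl-2,3-dihydro-1-benzofuran F4. A Mizoroki–Heck reaction (Pd(OAc)2, P(o-tol)3, Et3N, MeCN, 85 °C) with 1-bromo-3,5-bis(tert-butyldimethylsilyloxy)benzene F5, made from commercial 5-bromoresorcinol (TBSCl, imidazole, DMF), should give the E-configured hexakis(tert-butyldimethylsilyl) ether of the target F6. Fluoride (Et3N·3HF, THF, rt) then removes the six silyl groups without acid and gives 11.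

Step 5 (ring closure and olefination in one flask). What may go wrong: intermolecular reaction of the alkoxide with the formyl group of a second molecule (hemiacetal formation, hydride transfer) competing with ring closure, or attack of the phosphonate anion on material that has not yet cyclised. Fallback, from 3 back to 9: the activating group is changed to a nitrile, which cannot accept the alkoxide or a hydride. α-Arylation of 3 with 3-bromo-4-fluorobenzonitrile (Pd2(dba)3, Xantphos, K3PO4, toluene, 80 °C; the weak base and non-polar solvent should keep the product enolate from closing to a benzofuran) gives rac-3-[2-(3,4-dimethoxyphenyl)-1-(3,5-dimethoxyphenyl)-2-oxoethyl]-4-fluorobenzonitrile F7. Transfer hydrogenation under the conditions of step 3 gives 3-[(1S,2S)-2-(3,4-dimethoxyphenyl)-1-(3,5-dimethoxyphenyl)-2-hydroxyethyl]-4-fluorobenzonitrile F8. KN(SiMe3)2 in THF at 0 °C closes the ring to (2S,3S)-2-(3,4-dimethoxyphenyl)-3-(3,5-dimethoxyphenyl)-2,3-dihydro-1-benzofuran-5-carbonitrile F9. iBu2AlH (CH2Cl2, −78 °C, then 1 M HCl) reduces the nitrile to aldehyde 9, which is isolated and olefinated with 8 as in step 5.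

Further compounds
F1 | step 3 | (1S,2R)-1-(3,4-dimethoxyphenyl)-2-(3,5-dimethoxyphenyl)-2-[5-(1,3-dioxolan-2-yl)-2-fluorophenyl]ethan-1-ol | O[C@H](c1ccc(OC)c(OC)c1)[C@H](c1cc(OC)cc(OC)c1)c1cc(C2OCCO2)ccc1F
F2 | step 6 | (2S,3S)-2-(3,4-dihydroxyphenyl)-3-(3,5-dihydroxyphenyl)-2,3-dihydro-1-benzofuran-5-carbaldehyde | O=Cc1ccc2c(c1)[C@H](c1cc(O)cc(O)c1)[C@@H](c1ccc(O)c(O)c1)O2
F3 | step 6 | (2S,3S)-2-[3,4-bis(tert-butyldimethylsilyloxy)phenyl]-3-[3,5-bis(tert-butyldimethylsilyloxy)phenyl]-2,3-dihydro-1-benzofuran-5-carbaldehyde | O=Cc1ccc2c(c1)[C@H](c1cc(O[Si](C)(C)C(C)(C)C)cc(O[Si](C)(C)C(C)(C)C)c1)[C@@H](c1ccc(O[Si](C)(C)C(C)(C)C)c(O[Si](C)(C)C(C)(C)C)c1)O2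
F4 | step 6 | (2S,3S)-2-[3,4-bis(tert-butyldimethylsilyloxy)phenyl]-3-[3,5-bis(tert-butyldimethylsilyloxy)phenyl]-5-ethenyl-2,3-dihydro-1-benzofuran | C=Cc1ccc2c(c1)[C@H](c1cc(O[Si](C)(C)C(C)(C)C)cc(O[Si](C)(C)C(C)(C)C)c1)[C@@H](c1ccc(O[Si](C)(C)C(C)(C)C)c(O[Si](C)(C)C(C)(C)C)c1)O2
F5 | step 6 | 1-bromo-3,5-bis(tert-butyldimethylsilyloxy)benzene | CC(C)(C)[Si](C)(C)Oc1cc(Br)cc(O[Si](C)(C)C(C)(C)C)c1
F6 | step 6 | (2S,3S)-2-[3,4-bis(tert-butyldimethylsilyloxy)phenyl]-3-[3,5-bis(tert-butyldimethylsilyloxy)phenyl]-5-[(E)-2-[3,5-bis(tert-butyldimethylsilyloxy)phenyl]ethenyl]-2,3-dihydro-1-benzofuran | CC(C)(C)[Si](C)(C)Oc1cc(O[Si](C)(C)C(C)(C)C)cc(/C=C/c2ccc3c(c2)[C@H](c2cc(O[Si](C)(C)C(C)(C)C)cc(O[Si](C)(C)C(C)(C)C)c2)[C@@H](c2ccc(O[Si](C)(C)C(C)(C)C)c(O[Si](C)(C)C(C)(C)C)c2)O3)c1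
F7 | step 5 | rac-3-[2-(3,4-dimethoxyphenyl)-1-(3,5-dimethoxyphenyl)-2-oxoethyl]-4-fluorobenzonitrile | O=C(c1ccc(OC)c(OC)c1)C(c1cc(OC)cc(OC)c1)c1cc(C#N)ccc1F
F8 | step 5 | 3-[(1S,2S)-2-(3,4-dimethoxyphenyl)-1-(3,5-dimethoxyphenyl)-2-hydroxyethyl]-4-fluorobenzonitrile | O[C@H](c1ccc(OC)c(OC)c1)[C@@H](c1cc(OC)cc(OC)c1)c1cc(C#N)ccc1F
F9 | step 5 | (2S,3S)-2-(3,4-dimethoxyphenyl)-3-(3,5-dimethoxyphenyl)-2,3-dihydro-1-benzofuran-5-carbonitrile | N#Cc1ccc2c(c1)[C@H](c1cc(OC)cc(OC)c1)[C@@H](c1ccc(OC)c(OC)c1)O2
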